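**Plan**
- Retrosynthesis: after removal of three benzyl and two silyl groups, the lactone bond C4–C5 and the bond from the methylene C7 to the tetrasubstituted arene are cut in one operation. This gives an iodomethyl (R)-2-arylmethylbut-3-enoate and an aryl iodide that carries the protected 1,3-diol.
- Enabling feature: in the γ-lactone ring O1–C2–C3–C4–C5, C5 is a CH2 bonded to the acyloxy oxygen (a radical site that an I–CH2–O–C(=O) group delivers) and its neighbour C4 carries the arylmethyl carbon C7. The array C5–C4–C7–aryl is what addition of that radical to a vinyl group on C3, followed by arylation of C7, builds.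
- The ester is cut further at O–C5 (carboxylate alkylation) and at C3–CH2Ar (dienolate alkylation); the aryl iodide is cut between its two side-chain stereocenters (aldol) and at the aryl–CH2 carbon (one-carbon homologation of iodinated o-vanillin).
- Forward order: the two fragments are made separately and joined in the step that closes the lactone and attaches the arene; hydrogenolysis and desilylation follow.
- Stereochemistry: C3 comes from an oxazolidinone-controlled deconjugative alkylation, C4 from C3 in the radical ring closure (trans), and both side-chain centers from an oxazolidinone-controlled magnesium-catalysed anti-aldol reaction.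

Key step: step 15

Remark on the chemistry: the lactone is numbered O1, C2 (C=O), C3, C4, C5 (OCH2), and C7 is the methylene between C4 and the tetrasubstituted ring. The sense of induction in step 12 is assumed to follow the chelated Z-enolate model that holds for alkylations with the same auxiliary; if it proved opposite, the enantiomeric auxiliary would be used there.

**Route**

Step 1
Reactants: 1 (4R)-4-benzyl-1,3-oxazolidin-2-one; 2 (E)-but-2-enoyl chloride
Product: 4 (4R)-4-benzyl-3-[(2E)-but-2-enoyl]-1,3-oxazolidin-2-one, via lithium oxazolidinide 3 (not isolated)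
Conditions: n-BuLi, THF, −78 °C; then 2, −78 to 0 °C
Reagents that add atoms: none
Why: N-acylation of the lithiated oxazolidinone by an acid chloride is the standard attachment of this auxiliary and creates no stereocenter.

Step 2
Reactants: 5 [4-(benzyloxy)-3-methoxyphenyl]methanol
Product: 6 1-(benzyloxy)-4-(bromomethyl)-2-methoxybenzene
Conditions: PBr3, Et2O, 0 °C; used without storage
Reagents that add atoms: phosphorus tribromide BrP(Br)Br
Why: Bromination of an electron-rich benzylic alcohol with PBr3 (substitution on the intermediate bromophosphite) is routine.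

Step 3
Reactants: 4 (4R)-4-benzyl-3-[(2E)-but-2-enoyl]-1,3-oxazolidin-2-one; 6 1-(benzyloxy)-4-(bromomethyl)-2-methoxybenzene
Product: 8 (4R)-4-benzyl-3-[(2R)-2-{[4-(benzyloxy)-3-methoxyphenyl]methyl}but-3-enoyl]-1,3-oxazolidin-2-one, via sodium Z-dienolate 7 (not isolated)
Conditions: NaN(SiMe3)2, THF, −78 °C; then 6, −78 to −40 °C
Reagents that add atoms: none
Why: In this deconjugative, auxiliary-controlled enolate alkylation the γ-deprotonated, sodium-chelated Z-dienolate should react at its α-carbon on the face opposite the auxiliary benzyl group, which sets the future C3 as R and leaves a terminal vinyl group.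

Step 4
Reactants: 8 (4R)-4-benzyl-3-[(2R)-2-{[4-(benzyloxy)-3-methoxyphenyl]methyl}but-3-enoyl]-1,3-oxazolidin-2-one
Product: 10 (2R)-2-{[4-(benzyloxy)-3-methoxyphenyl]methyl}but-3-enoic acid, via peroxy acid 9 (not isolated)
Conditions: LiOH, H2O2, THF/H2O, 0 °C; then Na2SO3; then aq. HCl to pH 3
Reagents that add atoms: hydrogen peroxide OO
Why: Hydroperoxide cleavage of an N-acyloxazolidinone uses a weakly basic, strongly nucleophilic anion that attacks the exocyclic carbonyl at 0 °C, so the allylic α-hydrogen should be neither epimerised nor the double bond moved into conjugation, and the auxiliary is recovered.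

Step 5
Reactants: 10 (2R)-2-{[4-(benzyloxy)-3-methoxyphenyl]methyl}but-3-enoic acid
Product: 11 chloromethyl (2R)-2-{[4-(benzyloxy)-3-methoxyphenyl]methyl}but-3-enoate
Conditions: ClCH2OSO2Cl, NaHCO3, Bu4NHSO4 (cat.), CH2Cl2/H2O, rt
Reagents that add atoms: chloromethyl chlorosulfate ClCOS(=O)(=O)Cl
Why: Phase-transfer O-alkylation of the carboxylate (SN2 at the CH2 with chlorosulfate as leaving group) is the standard entry to chloromethyl esters and runs at near-neutral pH, which protects the α-stereocenter.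

Step 6
Reactants: 11 chloromethyl (2R)-2-{[4-(benzyloxy)-3-methoxyphenyl]methyl}but-3-enoate
Product: 12 iodomethyl (2R)-2-{[4-(benzyloxy)-3-methoxyphenyl]methyl}but-3-enoate
Conditions: NaI, acetone, rt, dark
Reagents that add atoms: sodium iodide [Na+].[I-]
Why: Finkelstein exchange at the activated acyloxymethyl carbon is fast and is driven by precipitation of NaCl.

Step 7
Reactants: 13 2-hydroxy-3-methoxybenzaldehyde
Product: 14 2-hydroxy-5-iodo-3-methoxybenzaldehyde
Conditions: ICl, AcOH, rt
Reagents that add atoms: iodine monochloride ClI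
Why: Electrophilic aromatic iodination should go to the position para to the hydroxyl group, which is also meta to the formyl group.

Step 8
Reactants: 14 2-hydroxy-5-iodo-3-methoxybenzaldehyde
Product: 15 2-(benzyloxy)-5-iodo-3-methoxybenzaldehyde
Conditions: BnBr, K2CO3, DMF, 50 °C
Reagents that add atoms: benzyl bromide BrCc1ccccc1
Why: Williamson etherification of the phenoxide is routine and masks the phenol as a group removable by hydrogenolysis.

Step 9
Reactants: 15 2-(benzyloxy)-5-iodo-3-methoxybenzaldehyde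
Product: 17 2-[2-(benzyloxy)-5-iodo-3-methoxyphenyl]acetaldehyde, via methyl enol ether 16 (not isolated)
Conditions: Ph3P(CH2OMe)Cl, KOtBu, THF, 0 °C; then 2 M HCl, THF, 40 °C
Reagents that add atoms: (methoxymethyl)triphenylphosphonium chloride [Cl-].COC[P+](c1ccccc1)(c1ccccc1)c1ccccc1; water O
Why: Wittig methoxymethylenation followed by acid hydrolysis of the enol ether is the standard one-carbon homologation of an aryl aldehyde to an arylacetaldehyde.

Step 10
Reactants: 17 2-[2-(benzyloxy)-5-iodo-3-methoxyphenyl]acetaldehyde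
Product: 18 2-[2-(benzyloxy)-5-iodo-3-methoxyphenyl]acetic acid
Conditions: NaClO2, NaH2PO4, 2-methylbut-2-ene, t-BuOH/H2O, 0 °C to rt
Reagents that add atoms: sodium chlorite [Na+].[O-]Cl=O
Why: Pinnick oxidation converts the aldehyde to the acid under buffered conditions, and the alkene scavenger protects the electron-rich ring from hypochlorous acid.

Step 11
Reactants: 18 2-[2-(benzyloxy)-5-iodo-3-methoxyphenyl]acetic acid; 1 (4R)-4-benzyl-1,3-oxazolidin-2-one
Product: 20 (4R)-4-benzyl-3-{2-[2-(benzyloxy)-5-iodo-3-methoxyphenyl]acetyl}-1,3-oxazolidin-2-one, via mixed pivalic anhydride 19 (not isolated)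
Conditions: t-BuCOCl, Et3N, THF, −20 °C; then 1, LiCl, rt
Reagents that add atoms: none
Why: Acylation of the oxazolidinone by a mixed pivalic anhydride in the presence of LiCl and Et3N is a standard one-flask attachment of arylacetic acids.

Step 12
Reactants: 20 (4R)-4-benzyl-3-{2-[2-(benzyloxy)-5-iodo-3-methoxyphenyl]acetyl}-1,3-oxazolidin-2-one; 21 4-(benzyloxy)-3-methoxybenzaldehyde
Product: 23 (4R)-4-benzyl-3-[(2S,3R)-2-[2-(benzyloxy)-5-iodo-3-methoxyphenyl]-3-[4-(benzyloxy)-3-methoxyphenyl]-3-hydroxypropanoyl]-1,3-oxazolidin-2-one, via trimethylsilyl ether 22 (not isolated)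
Conditions: MgCl2 (20 mol %), Et3N, Me3SiCl, EtOAc, rt; then MeOH, CF3CO2H (cat.)
Reagents that add atoms: none
Why: In the magnesium halide-catalysed direct anti-aldol reaction of N-acyloxazolidinones with aromatic aldehydes, the magnesium-chelated Z-enolate should add through a boat transition state on the face away from the auxiliary benzyl group, which sets both side-chain centers (anti), while silylation of the aldolate makes the step irreversible.

Step 13
Reactants: 23 (4R)-4-benzyl-3-[(2S,3R)-2-[2-(benzyloxy)-5-iodo-3-methoxyphenyl]-3-[4-(benzyloxy)-3-methoxyphenyl]-3-hydroxypropanoyl]-1,3-oxazolidin-2-one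
Product: 24 (1R,2R)-2-[2-(benzyloxy)-5-iodo-3-methoxyphenyl]-1-[4-(benzyloxy)-3-methoxyphenyl]propane-1,3-diol
Conditions: LiBH4, MeOH (1 equiv), THF, 0 °C
Reagents that add atoms: none
Why: Reductive removal of the auxiliary with LiBH4 gives the 1,3-diol directly without touching either stereocenter, the aryl iodide or the benzyl ethers.

Step 14
Reactants: 24 (1R,2R)-2-[2-(benzyloxy)-5-iodo-3-methoxyphenyl]-1-[4-(benzyloxy)-3-methoxyphenyl]propane-1,3-diol
Product: 25 (1R,2R)-2-[2-(benzyloxy)-5-iodo-3-methoxyphenyl]-1-[4-(benzyloxy)-3-methoxyphenyl]-1,3-bis(tert-butyldimethylsilyloxy)propane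
Conditions: t-BuMe2SiOTf, 2,6-lutidine, CH2Cl2, 0 °C
Reagents that add atoms: tert-butyldimethylsilyl triflate CC(C)(C)[Si](C)(C)OS(=O)(=O)C(F)(F)F
Why: Silylation with the silyl triflate protects both the primary and the hindered benzylic hydroxyl group as ethers that are cleaved later by fluoride without acid.

Step 15
Reactants: 12 iodomethyl (2R)-2-{[4-(benzyloxy)-3-methoxyphenyl]methyl}but-3-enoate; 25 (1R,2R)-2-[2-(benzyloxy)-5-iodo-3-methoxyphenyl]-1-[4-(benzyloxy)-3-methoxyphenyl]-1,3-bis(tert-butyldimethylsilyloxy)propane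
Product: 26 (3R,4R)-3-{[4-(benzyloxy)-3-methoxyphenyl]methyl}-4-({4-(benzyloxy)-3-[(1R,2R)-1-[4-(benzyloxy)-3-methoxyphenyl]-1,3-bis(tert-butyldimethylsilyloxy)propan-2-yl]-5-methoxyphenyl}methyl)oxolan-2-one
Conditions: NiBr2·glyme (5–10 mol %), 4,4′-di-tert-butyl-2,2′-bipyridine, Mn powder, N,N-dimethylacetamide, 50 °C, slow addition of 12
Reagents that add atoms: none
Why: Proposed new method: zerovalent nickel (from NiBr2·glyme and Mn) should insert into the aryl–iodine bond of 25 to give an aryl iodide complex of divalent nickel, while monovalent nickel abstracts iodine from the weak O–CH2–I bond of 12; the nucleophilic acyloxymethyl radical then adds, through the s-cis ester rotamer, to the internal carbon of the vinyl group, and the primary radical left on C7 is captured by the arylnickel species and released by reductive elimination from trivalent nickel as the C7–aryl bond, Mn closing the cycle. The closest known reaction type is the nickel-catalysed reductive cyclisation–arylation of alkene-tethered alkyl halides (acetal- or ether-tethered bromides) with aryl iodides, together with the nickel-catalysed arylation of 1-acyloxyalkyl halides; an ester-tethered iodomethyl carboxylate has not been used in it. The lactone ring closes in the 5-exo-trig radical mode (C5 onto C4), the 6-endo mode being disfavoured at the unsubstituted vinyl terminus. The new stereocenter C4 is controlled by C3: in the chair-like transition state the C3 arylmethyl group sits pseudo-equatorial, so the new C4–C7 bond ends up trans to it and gives the 3R,4R lactone, which is also the more stable isomer. The step needs ring closure to outrun capture of the uncyclised radical (which would give an arylmethyl ester) and needs cross-selectivity between the two iodides; a low nickel loading, slow addition of 12, 50 °C and the polar amide solvent (which raises the share of the s-cis rotamer) serve the first, and the different activation modes of the sp2 iodide (oxidative addition) and the α-oxygenated sp3 iodide (halogen abstraction) secure the second. The neutral medium should leave the allylic C3–H untouched until the ring has formed.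

Step 16
Reactants: 26 (3R,4R)-3-{[4-(benzyloxy)-3-methoxyphenyl]methyl}-4-({4-(benzyloxy)-3-[(1R,2R)-1-[4-(benzyloxy)-3-methoxyphenyl]-1,3-bis(tert-butyldimethylsilyloxy)propan-2-yl]-5-methoxyphenyl}methyl)oxolan-2-one
Product: 27 (3R,4R)-4-({3-[(1R,2R)-1,3-bis(tert-butyldimethylsilyloxy)-1-(4-hydroxy-3-methoxyphenyl)propan-2-yl]-4-hydroxy-5-methoxyphenyl}methyl)-3-[(4-hydroxy-3-methoxyphenyl)methyl]oxolan-2-one
Conditions: H2 (1 atm), Pd/C, EtOAc/EtOH, rt
Reagents that add atoms: none
Why: Hydrogenolysis of the three aryl benzyl ethers is carried out while the benzylic oxygen is still a bulky silyl ether, which should shield that C–O bond from reductive cleavage.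

Step 17
Reactants: 27 (3R,4R)-4-({3-[(1R,2R)-1,3-bis(tert-butyldimethylsilyloxy)-1-(4-hydroxy-3-methoxyphenyl)propan-2-yl]-4-hydroxy-5-methoxyphenyl}methyl)-3-[(4-hydroxy-3-methoxyphenyl)methyl]oxolan-2-one
Product: 28 (3R,4R)-4-({3-[(1R,2R)-1,3-dihydroxy-1-(4-hydroxy-3-methoxyphenyl)propan-2-yl]-4-hydroxy-5-methoxyphenyl}methyl)-3-[(4-hydroxy-3-methoxyphenyl)methyl]oxolan-2-one
Conditions: Bu4NF, AcOH (1:1), THF, 0 °C to rt
Reagents that add atoms: none
Why: Fluoride desilylation buffered with acetic acid frees both hydroxyl groups without the acid that could ionise the p-hydroxybenzylic carbinol and close a dihydrobenzofuran with the neighbouring phenol.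

**Compound list**

1 | (4R)-4-benzyl-1,3-oxazolidin-2-one | O=C1N[C@H](Cc2ccccc2)CO1 | starting material
2 | (E)-but-2-enoyl chloride | C/C=C/C(Cl)=O | starting material
3 | lithium (4R)-4-benzyl-2-oxo-1,3-oxazolidin-3-ide | [Li+].O=C1[N-][C@H](Cc2ccccc2)CO1 | intermediate (not isolated)
4 | (4R)-4-benzyl-3-[(2E)-but-2-enoyl]-1,3-oxazolidin-2-one | C/C=C/C(=O)N1[C@H](Cc2ccccc2)COC1=O | intermediate
5 | [4-(benzyloxy)-3-methoxyphenyl]methanol | COc1cc(CO)ccc1OCc1ccccc1 | starting material
6 | 1-(benzyloxy)-4-(bromomethyl)-2-methoxybenzene | COc1cc(CBr)ccc1OCc1ccccc1 | intermediate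
7 | sodium (1Z)-1-[(4R)-4-benzyl-2-oxo-1,3-oxazolidin-3-yl]buta-1,3-dien-1-olate | [Na+].[O-]/C(=C\C=C)N1[C@H](Cc2ccccc2)COC1=O | intermediate (not isolated)
8 | (4R)-4-benzyl-3-[(2R)-2-{[4-(benzyloxy)-3-methoxyphenyl]methyl}but-3-enoyl]-1,3-oxazolidin-2-one | C=C[C@@H](Cc1ccc(OCc2ccccc2)c(OC)c1)C(=O)N1[C@H](Cc2ccccc2)COC1=O | intermediate
9 | (2R)-2-{[4-(benzyloxy)-3-methoxyphenyl]methyl}but-3-eneperoxoic acid | C=C[C@@H](Cc1ccc(OCc2ccccc2)c(OC)c1)C(=O)OO | intermediate (not isolated)
10 | (2R)-2-{[4-(benzyloxy)-3-methoxyphenyl]methyl}but-3-enoic acid | C=C[C@@H](Cc1ccc(OCc2ccccc2)c(OC)c1)C(=O)O | intermediate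
11 | chloromethyl (2R)-2-{[4-(benzyloxy)-3-methoxyphenyl]methyl}but-3-enoate | C=C[C@@H](Cc1ccc(OCc2ccccc2)c(OC)c1)C(=O)OCCl | intermediate
12 | iodomethyl (2R)-2-{[4-(benzyloxy)-3-methoxyphenyl]methyl}but-3-enoate | C=C[C@@H](Cc1ccc(OCc2ccccc2)c(OC)c1)C(=O)OCI | intermediate
13 | 2-hydroxy-3-methoxybenzaldehyde | COc1cccc(C=O)c1O | starting material
14 | 2-hydroxy-5-iodo-3-methoxybenzaldehyde | COc1cc(I)cc(C=O)c1O | intermediate
15 | 2-(benzyloxy)-5-iodo-3-methoxybenzaldehyde | COc1cc(I)cc(C=O)c1OCc1ccccc1 | intermediate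
16 | 2-(benzyloxy)-5-iodo-1-methoxy-3-(2-methoxyethenyl)benzene (E/Z mixture) | COC=Cc1cc(I)cc(OC)c1OCc1ccccc1 | intermediate (not isolated)
17 | 2-[2-(benzyloxy)-5-iodo-3-methoxyphenyl]acetaldehyde | O=CCc1cc(I)cc(OC)c1OCc1ccccc1 | intermediate
18 | 2-[2-(benzyloxy)-5-iodo-3-methoxyphenyl]acetic acid | OC(=O)Cc1cc(I)cc(OC)c1OCc1ccccc1 | intermediate
19 | 2-[2-(benzyloxy)-5-iodo-3-methoxyphenyl]acetic 2,2-dimethylpropanoic anhydride | CC(C)(C)C(=O)OC(=O)Cc1cc(I)cc(OC)c1OCc1ccccc1 | intermediate (not isolated)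
20 | (4R)-4-benzyl-3-{2-[2-(benzyloxy)-5-iodo-3-methoxyphenyl]acetyl}-1,3-oxazolidin-2-one | O=C(Cc1cc(I)cc(OC)c1OCc1ccccc1)N1[C@H](Cc2ccccc2)COC1=O | intermediate
21 | 4-(benzyloxy)-3-methoxybenzaldehyde | COc1cc(C=O)ccc1OCc1ccccc1 | starting material
22 | (4R)-4-benzyl-3-[(2S,3R)-2-[2-(benzyloxy)-5-iodo-3-methoxyphenyl]-3-[4-(benzyloxy)-3-methoxyphenyl]-3-(trimethylsilyloxy)propanoyl]-1,3-oxazolidin-2-one | COc1cc(I)cc([C@H](C(=O)N2[C@H](Cc3ccccc3)COC2=O)[C@@H](O[Si](C)(C)C)c2ccc(OCc3ccccc3)c(OC)c2)c1OCc1ccccc1 | intermediate (not isolated)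
23 | (4R)-4-benzyl-3-[(2S,3R)-2-[2-(benzyloxy)-5-iodo-3-methoxyphenyl]-3-[4-(benzyloxy)-3-methoxyphenyl]-3-hydroxypropanoyl]-1,3-oxazolidin-2-one | COc1cc(I)cc([C@H](C(=O)N2[C@H](Cc3ccccc3)COC2=O)[C@@H](O)c2ccc(OCc3ccccc3)c(OC)c2)c1OCc1ccccc1 | intermediate
24 | (1R,2R)-2-[2-(benzyloxy)-5-iodo-3-methoxyphenyl]-1-[4-(benzyloxy)-3-methoxyphenyl]propane-1,3-diol | COc1cc(I)cc([C@H](CO)[C@@H](O)c2ccc(OCc3ccccc3)c(OC)c2)c1OCc1ccccc1 | intermediate
25 | (1R,2R)-2-[2-(benzyloxy)-5-iodo-3-methoxyphenyl]-1-[4-(benzyloxy)-3-methoxyphenyl]-1,3-bis(tert-butyldimethylsilyloxy)propane | COc1cc(I)cc([C@H](CO[Si](C)(C)C(C)(C)C)[C@@H](O[Si](C)(C)C(C)(C)C)c2ccc(OCc3ccccc3)c(OC)c2)c1OCc1ccccc1 | intermediate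
26 | (3R,4R)-3-{[4-(benzyloxy)-3-methoxyphenyl]methyl}-4-({4-(benzyloxy)-3-[(1R,2R)-1-[4-(benzyloxy)-3-methoxyphenyl]-1,3-bis(tert-butyldimethylsilyloxy)propan-2-yl]-5-methoxyphenyl}methyl)oxolan-2-one | COc1cc(C[C@H]2C(=O)OC[C@@H]2Cc2cc(OC)c(OCc3ccccc3)c([C@H](CO[Si](C)(C)C(C)(C)C)[C@@H](O[Si](C)(C)C(C)(C)C)c3ccc(OCc4ccccc4)c(OC)c3)c2)ccc1OCc1ccccc1 | intermediate
27 | (3R,4R)-4-({3-[(1R,2R)-1,3-bis(tert-butyldimethylsilyloxy)-1-(4-hydroxy-3-methoxyphenyl)propan-2-yl]-4-hydroxy-5-methoxyphenyl}methyl)-3-[(4-hydroxy-3-methoxyphenyl)methyl]oxolan-2-one | COc1cc(C[C@H]2C(=O)OC[C@@H]2Cc2cc(OC)c(O)c([C@H](CO[Si](C)(C)C(C)(C)C)[C@@H](O[Si](C)(C)C(C)(C)C)c3ccc(O)c(OC)c3)c2)ccc1O | intermediate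
28 | (3R,4R)-4-({3-[(1R,2R)-1,3-dihydroxy-1-(4-hydroxy-3-methoxyphenyl)propan-2-yl]-4-hydroxy-5-methoxyphenyl}methyl)-3-[(4-hydroxy-3-methoxyphenyl)methyl]oxolan-2-one | COc1cc(C[C@H]2C(=O)OC[C@@H]2Cc2cc(OC)c(O)c([C@H](CO)[C@@H](O)c3ccc(O)c(OC)c3)c2)ccc1O | target

**Step count**

Total: 17 steps. Longest linear sequence: 11 steps (steps 7 to 17).

**Steps most likely to fail, with fallbacks**

Step 15 (proposed new method). The acyloxymethyl radical may be captured by the arylnickel species before it cyclises, because rotation of the ester to the s-cis rotamer is slow; the C3 hydrogen may also be lost with migration of the double bond into conjugation. The fallback uses only known lignan-lactone chemistry, sets out from 25 and comes back to the route at 26. Iodine–magnesium exchange on 25 (i-PrMgCl·LiCl, THF, −20 °C) and quenching with DMF would give 4-(benzyloxy)-3-[(1R,2R)-1-[4-(benzyloxy)-3-methoxyphenyl]-1,3-bis(tert-butyldimethylsilyloxy)propan-2-yl]-5-methoxybenzaldehyde F1. Stobbe condensation with dimethyl succinate (NaOMe, MeOH, reflux) would give the (E)-arylidene succinic half-ester F2. Asymmetric hydrogenation with a cationic rhodium bisphosphine catalyst ([Rh(cod)2]BF4 with the enantiomer of Me-DuPhos that delivers the 3R acid; benzyl and silyl ethers are not touched) would give the (3R)-half-ester F3. Reduction of the ester in its carboxylate salt (Ca(BH4)2, EtOH) and lactonisation on mild acidification would give the (4R)-4-arylmethyl lactone F4. Alkylation of its lithium enolate (LiN(SiMe3)2, THF, −78 °C) with bromide 6, trans to the C4 substituent, would give 26. In this sequence C4 comes from the hydrogenation and C3 from C4, and acid 10 is not needed.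

Step 12. Anti selectivity may be eroded, or the acidic α-aryl center epimerised, by the amine under the reversible soft-enolisation conditions; the silylated aldolate may also revert. The fallback sets out from 20 and comes back at 23, and it changes the enolate and the transition state. The dibutylboron Z-enolate of 20 would be preformed (Bu2BOTf, i-Pr2NEt, CH2Cl2, −78 °C) and added to aldehyde 21 that has been precomplexed with Et2AlCl. The boron-chelated enolate should then react through an open transition state on the same face, under kinetic control at −78 °C, to give the same anti adduct 23 directly. No new compound is made.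

Step 13. Retro-aldol cleavage of the lithium aldolate (an α-aryl-stabilised enolate leaving from an aromatic aldehyde) may compete with hydride attack on the imide. The fallback sets out from 23 and comes back at 25, and it removes the free aldolate from the reduction. The carbinol would be silylated first (t-BuMe2SiOTf, 2,6-lutidine, CH2Cl2, 0 °C) to give (4R)-4-benzyl-3-[(2S,3R)-2-[2-(benzyloxy)-5-iodo-3-methoxyphenyl]-3-[4-(benzyloxy)-3-methoxyphenyl]-3-(tert-butyldimethylsilyloxy)propanoyl]-1,3-oxazolidin-2-one F5. LiBH4 (THF, MeOH, 0 °C) would then give (2R,3R)-2-[2-(benzyloxy)-5-iodo-3-methoxyphenyl]-3-[4-(benzyloxy)-3-methoxyphenyl]-3-(tert-butyldimethylsilyloxy)propan-1-ol F6, and silylation of the primary alcohol (t-BuMe2SiCl, imidazole, DMF) would give 25.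

Further compounds
F1 | step 15 | 4-(benzyloxy)-3-[(1R,2R)-1-[4-(benzyloxy)-3-methoxyphenyl]-1,3-bis(tert-butyldimethylsilyloxy)propan-2-yl]-5-methoxybenzaldehyde | COc1cc(C=O)cc([C@H](CO[Si](C)(C)C(C)(C)C)[C@@H](O[Si](C)(C)C(C)(C)C)c2ccc(OCc3ccccc3)c(OC)c2)c1OCc1ccccc1
F2 | step 15 | (3E)-4-{4-(benzyloxy)-3-[(1R,2R)-1-[4-(benzyloxy)-3-methoxyphenyl]-1,3-bis(tert-butyldimethylsilyloxy)propan-2-yl]-5-methoxyphenyl}-3-(methoxycarbonyl)but-3-enoic acid | COC(=O)/C(=C/c1cc(OC)c(OCc2ccccc2)c([C@H](CO[Si](C)(C)C(C)(C)C)[C@@H](O[Si](C)(C)C(C)(C)C)c2ccc(OCc3ccccc3)c(OC)c2)c1)CC(=O)O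
F3 | step 15 | (3R)-4-{4-(benzyloxy)-3-[(1R,2R)-1-[4-(benzyloxy)-3-methoxyphenyl]-1,3-bis(tert-butyldimethylsilyloxy)propan-2-yl]-5-methoxyphenyl}-3-(methoxycarbonyl)butanoic acid | COC(=O)[C@H](Cc1cc(OC)c(OCc2ccccc2)c([C@H](CO[Si](C)(C)C(C)(C)C)[C@@H](O[Si](C)(C)C(C)(C)C)c2ccc(OCc3ccccc3)c(OC)c2)c1)CC(=O)O
F4 | step 15 | (4R)-4-({4-(benzyloxy)-3-[(1R,2R)-1-[4-(benzyloxy)-3-methoxyphenyl]-1,3-bis(tert-butyldimethylsilyloxy)propan-2-yl]-5-methoxyphenyl}methyl)oxolan-2-one | O=C1C[C@@H](Cc2cc(OC)c(OCc3ccccc3)c([C@H](CO[Si](C)(C)C(C)(C)C)[C@@H](O[Si](C)(C)C(C)(C)C)c3ccc(OCc4ccccc4)c(OC)c3)c2)CO1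
F0 | step 12 | none | none
F5 | step 13 | (4R)-4-benzyl-3-[(2S,3R)-2-[2-(benzyloxy)-5-iodo-3-methoxyphenyl]-3-[4-(benzyloxy)-3-methoxyphenyl]-3-(tert-butyldimethylsilyloxy)propanoyl]-1,3-oxazolidin-2-one | COc1cc(I)cc([C@H](C(=O)N2[C@H](Cc3ccccc3)COC2=O)[C@@H](O[Si](C)(C)C(C)(C)C)c2ccc(OCc3ccccc3)c(OC)c2)c1OCc1ccccc1
F6 | step 13 | (2R,3R)-2-[2-(benzyloxy)-5-iodo-3-methoxyphenyl]-3-[4-(benzyloxy)-3-methoxyphenyl]-3-(tert-butyldimethylsilyloxy)propan-1-ol | COc1cc(I)cc([C@H](CO)[C@@H](O[Si](C)(C)C(C)(C)C)c2ccc(OCc3ccccc3)c(OC)c2)c1OCc1ccccc1
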